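**Strategy.** Labdane numbering is used. The route rests on disconnecting ring B between the ring-fusion carbon C5 and the acetoxy carbon C6. The C6 oxygen is γ to the C19 ester carbonyl (O–C6–C5–C4–C19=O), the pattern left by a ketyl–enoate coupling. Accordingly, SmI2 reduces an open-chain β,γ-unsaturated aldehyde (C6) to a ketyl that adds 6-exo to C5 of an (E)-enoate (C5=C4–C19). This closes ring B and sets C5 and C6 in one operation through a chair anchored by C9 and C10. These two centres come from an enantioselective Ireland–Claisen rearrangement; ring A is closed afterwards by ester enolate alkylation and C4 methylation.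

Key step: step 11

Assumption: in step 6 the (4R,5R)-boron controller with i-Pr2NEt in CH2Cl2 is taken to give the ketene acetal geometry and facial sense shown; if either is reversed, Et3N in toluene/hexane or the enantiomeric controller is used and nothing else changes.

"Silyl enynyl" below means the (2Z)-3-methyl-5-(trimethylsilyl)pent-2-en-4-yn-1-yl side chain.

Step 1
Reactants: 1 geranyl acetate
Product: 2 (2E)-6-hydroxy-3-methylhex-2-en-1-yl acetate
Conditions: O3, CH2Cl2/MeOH, pyridine, −78 °C; then NaBH4, −78 → 0 °C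
Reagents that add atoms: ozone, [O-][O+]=O
Why: Chemoselective ozonolysis with reductive work-up should cleave only the electron-rich 6,7-alkene, because the allylic acetate deactivates the 2,3-alkene, and the (E)-geometry is untouched.

Step 2
Reactants: 2 (2E)-6-hydroxy-3-methylhex-2-en-1-yl acetate
Product: 3 (2E)-6-chloro-3-methylhex-2-en-1-yl acetate
Conditions: NCS, PPh3, CH2Cl2, 0 °C → rt
Reagents that add atoms: N-chlorosuccinimide, O=C1CCC(=O)N1Cl
Why: Appel-type chlorination of the primary alcohol gives a chloride that is inert to all later steps until the ring A closure.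

Step 3
Reactants: 4 (2Z)-3-methylpent-2-en-4-yn-1-ol
Product: 6 (2Z)-3-methyl-5-(trimethylsilyl)pent-2-en-4-yn-1-ol, via bis-silyl ether 5 (not isolated)
Conditions: n-BuLi (2.2 equiv), THF, −78 → 0 °C; Me3SiCl (2.3 equiv); then 1 M HCl, THF, rt
Reagents that add atoms: chlorotrimethylsilane, C[Si](C)(C)Cl
Why: Silylation of the alkoxide/acetylide dianion followed by selective hydrolysis of the O–Si bond masks the acidic alkyne C–H for the later enolate steps.

Step 4
Reactants: 6 (2Z)-3-methyl-5-(trimethylsilyl)pent-2-en-4-yn-1-ol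
Product: 7 [(3Z)-5-bromo-3-methylpent-3-en-1-yn-1-yl]trimethylsilane
Conditions: CBr4, PPh3, CH2Cl2, 0 °C
Reagents that add atoms: carbon tetrabromide, BrC(Br)(Br)Br
Why: Appel bromination of the primary allylic alcohol proceeds by SN2 at 0 °C and should keep the (Z)-alkene.

Step 5
Reactants: 3 (2E)-6-chloro-3-methylhex-2-en-1-yl acetate; 7 [(3Z)-5-bromo-3-methylpent-3-en-1-yn-1-yl]trimethylsilane
Product: 8 (2E)-6-chloro-3-methylhex-2-en-1-yl (4Z)-5-methyl-7-(trimethylsilyl)hept-4-en-6-ynoate
Conditions: LiN(i-Pr)2 (LDA), THF, −78 °C; then 7, DMPU, −78 → −40 °C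
Reagents that add atoms: none
Why: Ester enolate alkylation (SN2) of the acetate enolate by the primary allylic bromide occurs below the temperature at which the allyl ester enolate itself rearranges, so the acetyl group of 3 becomes C8/C9.

Step 6
Reactants: 8 (2E)-6-chloro-3-methylhex-2-en-1-yl (4Z)-5-methyl-7-(trimethylsilyl)hept-4-en-6-ynoate
Product: 10 methyl (2R,3S)-3-(3-chloropropyl)-3-methyl-2-(silyl enynyl)pent-4-enoate, via carboxylic acid 9 (not isolated)
Conditions: (4R,5R)-2-bromo-4,5-diphenyl-1,3-bis{[3,5-bis(trifluoromethyl)phenyl]sulfonyl}-1,3,2-diazaborolidine (1.2 equiv), i-Pr2NEt, CH2Cl2, −78 → 4 °C; aqueous work-up; then Me3SiCHN2, PhMe/MeOH, 0 °C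
Reagents that add atoms: (trimethylsilyl)diazomethane, C[Si](C)(C)C=[N+]=[N-]
Why: Enantioselective Ireland–Claisen rearrangement: the boron ketene acetal with the side chain cis to O–B rearranges through a chair in which the (E)-allyl unit holds the C10 methyl axial and the chloropropyl chain equatorial, which sets C9 and C10 in the required relative sense, while the C2-symmetric sulfonamide controller on boron selects the face; the crude acid is then O-methylated.

Step 7
Reactants: 10 methyl (2R,3S)-3-(3-chloropropyl)-3-methyl-2-(silyl enynyl)pent-4-enoate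
Product: 12 allylsilane {(3R,4S)-4-(3-chloropropyl)-4-methyl-2-methylidene-3-(silyl enynyl)hex-5-en-1-yl}trimethylsilane, via tertiary carbinol 11 (not isolated)
Conditions: Me3SiCH2MgCl, CeCl3, THF, −78 °C → rt; then SiO2, CH2Cl2
Reagents that add atoms: (trimethylsilyl)methylmagnesium chloride, C[Si](C)(C)C[Mg]Cl
Why: Double addition of the weakly basic organocerium reagent to the ester and Peterson elimination of the resulting β-hydroxysilane on silica should give the 2-substituted allylsilane without epimerising C9.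

Step 8
Reactants: 12 allylsilane {(3R,4S)-4-(3-chloropropyl)-4-methyl-2-methylidene-3-(silyl enynyl)hex-5-en-1-yl}trimethylsilane
Product: 13 (4S,5S)-5-(3-chloropropyl)-5-methyl-3-methylidene-4-(silyl enynyl)hept-6-en-1-ol
Conditions: 1,3,5-trioxane, BF3·OEt2, CH2Cl2, −78 → −20 °C
Reagents that add atoms: 1,3,5-trioxane, C1OCOCO1
Why: Hosomi–Sakurai reaction: the allylsilane attacks BF3-activated formaldehyde at its terminal carbon (SE2′), which attaches C6 as a primary alcohol and regenerates the 1,1-disubstituted alkene as the C8 exo-methylene.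

Step 9
Reactants: 13 (4S,5S)-5-(3-chloropropyl)-5-methyl-3-methylidene-4-(silyl enynyl)hept-6-en-1-ol; 14 methyl acrylate
Product: 15 methyl (2E,4S,5S)-4-(3-chloropropyl)-8-hydroxy-4-methyl-6-methylidene-5-(silyl enynyl)oct-2-enoate
Conditions: methyl acrylate (excess), second-generation Hoveyda–Grubbs catalyst RuCl2(=CH-C6H4-2-Oi-Pr)(H2IMes) (10 mol%), CH2Cl2, 40 °C
Reagents that add atoms: none
Why: Olefin cross-metathesis of the monosubstituted vinyl group with the electron-poor acrylate should give the (E)-enoate, since the hindered 1,1-disubstituted methylene, the trisubstituted enyne alkene and the silyl alkyne react much more slowly.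

Step 10
Reactants: 15 methyl (2E,4S,5S)-4-(3-chloropropyl)-8-hydroxy-4-methyl-6-methylidene-5-(silyl enynyl)oct-2-enoate
Product: 16 methyl (2E,4S,5S)-4-(3-chloropropyl)-4-methyl-6-methylidene-5-(silyl enynyl)-8-oxooct-2-enoate
Conditions: Dess–Martin periodinane, NaHCO3, CH2Cl2, 0 °C
Reagents that add atoms: none
Why: Buffered Dess–Martin oxidation of the primary homoallylic alcohol should give the β,γ-unsaturated aldehyde without conjugation of the C8 methylene; it is used at once.

Step 11
Reactants: 16 methyl (2E,4S,5S)-4-(3-chloropropyl)-4-methyl-6-methylidene-5-(silyl enynyl)-8-oxooct-2-enoate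
Product: 17 methyl 2-{(1S,2S,5S,6R)-6-(3-chloropropyl)-2-hydroxy-6-methyl-4-methylidene-5-(silyl enynyl)cyclohexyl}acetate
Conditions: SmI2 (2.5 equiv), HMPA, t-BuOH, THF, −78 °C
Reagents that add atoms: none
Why: SmI2 reduces the C6 aldehyde to a samarium ketyl radical that adds to C5, the β-carbon of the (E)-enoate, and the resulting C4 α-ester radical is reduced by a second SmI2 to the samarium enolate and protonated by t-BuOH. The closest known reaction type is the SmI2-mediated ketyl–olefin (aldehyde–enoate) reductive cyclization. Ring B closes in the 6-exo-trig mode through a chair-like transition state. That chair is anchored by the equatorial C9 side chain and the axial C10 methyl fixed in step 6, so the enoate arm on C5 and the HMPA-solvated O–Sm on C6 both take equatorial positions, which places C5–H anti to the C10 methyl (the later trans ring fusion) and gives the 6α-hydroxyl anti to the C5 substituent. The step needs chemoselectivity for the enoate over the silyl enyne and exo-methylene and survival of the β,γ-unsaturated aldehyde; polarity matching of the nucleophilic ketyl with the electron-poor enoate, the quaternary C10 that favours closure, the inert primary chloride and the non-basic medium at −78 °C should secure this.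

Step 12
Reactants: 17 methyl 2-{(1S,2S,5S,6R)-6-(3-chloropropyl)-2-hydroxy-6-methyl-4-methylidene-5-(silyl enynyl)cyclohexyl}acetate
Product: 18 the C6 tert-butyldimethylsilyl ether of 17
Conditions: TBSOTf, 2,6-lutidine, CH2Cl2, 0 °C
Reagents that add atoms: tert-butyldimethylsilyl trifluoromethanesulfonate, CC(C)(C)[Si](C)(C)OS(=O)(=O)C(F)(F)F
Why: Silylation of the secondary alcohol prevents lactonisation and alkoxide interference in the enolate steps that follow.

Step 13
Reactants: 18 the C6 tert-butyldimethylsilyl ether of 17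
Product: 20 methyl (1S,4aR,5S,8S,8aR)-8-[(tert-butyldimethylsilyl)oxy]-1,4a-dimethyl-6-methylidene-5-(silyl enynyl)decahydronaphthalene-1-carboxylate, via cyclised ester 19 (not isolated)
Conditions: LiN(i-Pr)2 (LDA), THF/HMPA, −78 → 0 °C; then LiN(i-Pr)2, −78 → 0 °C; MeI, −78 °C → rt
Reagents that add atoms: iodomethane, CI
Why: Intramolecular ester enolate alkylation (6-exo-tet) by the primary chloride closes ring A, and C-methylation of the second, exocyclic ester enolate should occur on the α-face, opposite the axial C10 methyl, which makes C4 with the methyl equatorial and the ester axial, as established for decalin-4-carboxylate enolates.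

Step 14
Reactants: 20 methyl (1S,4aR,5S,8S,8aR)-8-[(tert-butyldimethylsilyl)oxy]-1,4a-dimethyl-6-methylidene-5-(silyl enynyl)decahydronaphthalene-1-carboxylate
Product: 21 methyl (1S,4aR,5S,8S,8aR)-8-hydroxy-1,4a-dimethyl-6-methylidene-5-[(2Z)-3-methylpent-2-en-4-yn-1-yl]decahydronaphthalene-1-carboxylate
Conditions: Bu4NF, THF, 0 → 45 °C
Reagents that add atoms: none
Why: Fluoride cleaves both the C6 silyl ether and the alkynyl C–Si bond, while the hindered axial methyl ester is left alone.

Step 15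
Reactants: 21 methyl (1S,4aR,5S,8S,8aR)-8-hydroxy-1,4a-dimethyl-6-methylidene-5-[(2Z)-3-methylpent-2-en-4-yn-1-yl]decahydronaphthalene-1-carboxylate
Product: 22 the 8-acetate of 21 (6α-acetate in labdane numbering)
Conditions: Ac2O, pyridine, DMAP (cat.), CH2Cl2, rt
Reagents that add atoms: acetic anhydride, CC(=O)OC(C)=O
Why: DMAP-catalysed acylation of the equatorial secondary alcohol proceeds with retention at C6.

Step 16
Reactants: 22 the 8-acetate of 21
Product: 23 methyl (1S,4aR,5S,8S,8aR)-8-acetoxy-1,4a-dimethyl-6-methylidene-5-[(2Z)-3-methylpenta-2,4-dien-1-yl]decahydronaphthalene-1-carboxylate (target)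
Conditions: H2 (1 atm), Pd/CaCO3 poisoned with Pb(OAc)2 (Lindlar catalyst), quinoline, EtOAc, rt
Reagents that add atoms: none
Why: Lindlar semi-hydrogenation of the terminal alkyne to the vinyl group completes the (Z)-diene, and the poisoned catalyst should not reduce the trisubstituted alkene or the exo-methylene.

**Compound list**

1 | geranyl acetate, (2E)-3,7-dimethylocta-2,6-dien-1-yl acetate | CC(C)=CCC/C(C)=C/COC(C)=O | starting material
2 | (2E)-6-hydroxy-3-methylhex-2-en-1-yl acetate | OCCC/C(C)=C/COC(C)=O | intermediate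
3 | (2E)-6-chloro-3-methylhex-2-en-1-yl acetate | ClCCC/C(C)=C/COC(C)=O | intermediate
4 | (2Z)-3-methylpent-2-en-4-yn-1-ol | C#C/C(C)=C\CO | starting material
5 | trimethyl{[(2Z)-3-methyl-5-(trimethylsilyl)pent-2-en-4-yn-1-yl]oxy}silane | C[Si](C)(C)C#C/C(C)=C\CO[Si](C)(C)C | intermediate (not isolated)
6 | (2Z)-3-methyl-5-(trimethylsilyl)pent-2-en-4-yn-1-ol | C[Si](C)(C)C#C/C(C)=C\CO | intermediate
7 | [(3Z)-5-bromo-3-methylpent-3-en-1-yn-1-yl]trimethylsilane | C[Si](C)(C)C#C/C(C)=C\CBr | intermediate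
8 | (2E)-6-chloro-3-methylhex-2-en-1-yl (4Z)-5-methyl-7-(trimethylsilyl)hept-4-en-6-ynoate | C[Si](C)(C)C#C/C(C)=C\CCC(=O)OC/C=C(\C)CCCCl | intermediate
9 | (2R,3S)-3-(3-chloropropyl)-3-methyl-2-[(2Z)-3-methyl-5-(trimethylsilyl)pent-2-en-4-yn-1-yl]pent-4-enoic acid | C[Si](C)(C)C#C/C(C)=C\C[C@H]([C@](C=C)(CCCCl)C)C(=O)O | intermediate (not isolated)
10 | methyl (2R,3S)-3-(3-chloropropyl)-3-methyl-2-[(2Z)-3-methyl-5-(trimethylsilyl)pent-2-en-4-yn-1-yl]pent-4-enoate | C[Si](C)(C)C#C/C(C)=C\C[C@H]([C@](C=C)(CCCCl)C)C(=O)OC | intermediate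
11 | (3R,4S)-4-(3-chloropropyl)-4-methyl-3-[(2Z)-3-methyl-5-(trimethylsilyl)pent-2-en-4-yn-1-yl]-1-(trimethylsilyl)-2-[(trimethylsilyl)methyl]hex-5-en-2-ol | C[Si](C)(C)C#C/C(C)=C\C[C@H]([C@](C=C)(CCCCl)C)C(O)(C[Si](C)(C)C)C[Si](C)(C)C | intermediate (not isolated)
12 | {(3R,4S)-4-(3-chloropropyl)-4-methyl-2-methylidene-3-[(2Z)-3-methyl-5-(trimethylsilyl)pent-2-en-4-yn-1-yl]hex-5-en-1-yl}trimethylsilane | C[Si](C)(C)C#C/C(C)=C\C[C@H]([C@](C=C)(CCCCl)C)C(=C)C[Si](C)(C)C | intermediate
13 | (4S,5S)-5-(3-chloropropyl)-5-methyl-3-methylidene-4-[(2Z)-3-methyl-5-(trimethylsilyl)pent-2-en-4-yn-1-yl]hept-6-en-1-ol | C[Si](C)(C)C#C/C(C)=C\C[C@H]([C@](C=C)(CCCCl)C)C(=C)CCO | intermediate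
14 | methyl acrylate | C=CC(=O)OC | starting material
15 | methyl (2E,4S,5S)-4-(3-chloropropyl)-8-hydroxy-4-methyl-6-methylidene-5-[(2Z)-3-methyl-5-(trimethylsilyl)pent-2-en-4-yn-1-yl]oct-2-enoate | C[Si](C)(C)C#C/C(C)=C\C[C@H]([C@](/C=C/C(=O)OC)(CCCCl)C)C(=C)CCO | intermediate
16 | methyl (2E,4S,5S)-4-(3-chloropropyl)-4-methyl-6-methylidene-5-[(2Z)-3-methyl-5-(trimethylsilyl)pent-2-en-4-yn-1-yl]-8-oxooct-2-enoate | C[Si](C)(C)C#C/C(C)=C\C[C@H]([C@](/C=C/C(=O)OC)(CCCCl)C)C(=C)CC=O | intermediate
17 | methyl 2-{(1S,2S,5S,6R)-6-(3-chloropropyl)-2-hydroxy-6-methyl-4-methylidene-5-[(2Z)-3-methyl-5-(trimethylsilyl)pent-2-en-4-yn-1-yl]cyclohexyl}acetate | C[Si](C)(C)C#C/C(C)=C\C[C@H]1C(=C)C[C@H](O)[C@@H](CC(=O)OC)[C@]1(C)CCCCl | intermediate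
18 | methyl 2-{(1S,2S,5S,6R)-2-[(tert-butyldimethylsilyl)oxy]-6-(3-chloropropyl)-6-methyl-4-methylidene-5-[(2Z)-3-methyl-5-(trimethylsilyl)pent-2-en-4-yn-1-yl]cyclohexyl}acetate | C[Si](C)(C)C#C/C(C)=C\C[C@H]1C(=C)C[C@H](O[Si](C)(C)C(C)(C)C)[C@@H](CC(=O)OC)[C@]1(C)CCCCl | intermediate
19 | methyl (4aR,5S,8S,8aS)-8-[(tert-butyldimethylsilyl)oxy]-4a-methyl-6-methylidene-5-[(2Z)-3-methyl-5-(trimethylsilyl)pent-2-en-4-yn-1-yl]decahydronaphthalene-1-carboxylate (both C1 epimers) | C[Si](C)(C)C#C/C(C)=C\C[C@H]1C(=C)C[C@H](O[Si](C)(C)C(C)(C)C)[C@@H]2[C@]1(C)CCCC2C(=O)OC | intermediate (not isolated)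
20 | methyl (1S,4aR,5S,8S,8aR)-8-[(tert-butyldimethylsilyl)oxy]-1,4a-dimethyl-6-methylidene-5-[(2Z)-3-methyl-5-(trimethylsilyl)pent-2-en-4-yn-1-yl]decahydronaphthalene-1-carboxylate | C[Si](C)(C)C#C/C(C)=C\C[C@H]1C(=C)C[C@H](O[Si](C)(C)C(C)(C)C)[C@@H]2[C@]1(C)CCC[C@]2(C)C(=O)OC | intermediate
21 | methyl (1S,4aR,5S,8S,8aR)-8-hydroxy-1,4a-dimethyl-6-methylidene-5-[(2Z)-3-methylpent-2-en-4-yn-1-yl]decahydronaphthalene-1-carboxylate | C#C/C(C)=C\C[C@H]1C(=C)C[C@H](O)[C@@H]2[C@]1(C)CCC[C@]2(C)C(=O)OC | intermediate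
22 | methyl (1S,4aR,5S,8S,8aR)-8-acetoxy-1,4a-dimethyl-6-methylidene-5-[(2Z)-3-methylpent-2-en-4-yn-1-yl]decahydronaphthalene-1-carboxylate | C#C/C(C)=C\C[C@H]1C(=C)C[C@H](OC(C)=O)[C@@H]2[C@]1(C)CCC[C@]2(C)C(=O)OC | intermediate
23 | methyl (1S,4aR,5S,8S,8aR)-8-acetoxy-1,4a-dimethyl-6-methylidene-5-[(2Z)-3-methylpenta-2,4-dien-1-yl]decahydronaphthalene-1-carboxylate | C=C/C(C)=C\C[C@H]1C(=C)C[C@H](OC(C)=O)[C@@H]2[C@]1(C)CCC[C@]2(C)C(=O)OC | target

**Step count.** Total: 16 steps. Longest linear sequence: 14 steps (steps 1, 2 and 5–16); the side-chain bromide takes 2 further steps (3 and 4).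

**Steps most likely to fail**

Step 11 (key step). The chair may not be followed cleanly (enoate arm axial, or the ketyl adding to the silyl enyne), and the β,γ-unsaturated aldehyde may isomerise or dimerise before it cyclises. The fallback sets out from 16 and closes the same bond by a polar, non-radical path. An intramolecular Stetter reaction with an N-heterocyclic carbene (from 2-mesityl-6,7-dihydro-5H-pyrrolo[2,1-c][1,2,4]triazolium chloride and i-Pr2NEt, toluene) should give the γ-keto ester methyl 2-{(1S,5S,6R)-6-(3-chloropropyl)-6-methyl-4-methylidene-5-(silyl enynyl)-2-oxocyclohexyl}acetate F1. Its C5 centre can equilibrate to the equatorial arrangement. An equilibrating Meerwein–Ponndorf–Verley reduction (Al(Oi-Pr)3, i-PrOH, toluene, heat) should then give the more stable equatorial alcohol, and the route is rejoined at 17.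

Step 9. Metathesis may be slow at the vinyl group on the quaternary carbon, or may compete at the C8 exo-methylene. The fallback sets out from acid 9, isolated after the aqueous work-up of step 6, so that the metathesis is run before the exo-methylene exists.
- Cross-metathesis of 9 with 14 under the same catalyst should give (2R,3S,4E)-3-(3-chloropropyl)-6-methoxy-3-methyl-2-(silyl enynyl)-6-oxohex-4-enoic acid F2.
- Oxalyl chloride with catalytic DMF converts it into the acid chloride F3.
- Negishi acylation (MeZnCl, Pd(PPh3)4, THF) gives the methyl ketone methyl (2E,4S,5R)-4-(3-chloropropyl)-4-methyl-5-(silyl enynyl)-6-oxohept-2-enoate F4.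
- Ketone-selective methylenation (Zn, CH2Br2, TiCl4) gives the isopropenyl compound methyl (2E,4S,5S)-4-(3-chloropropyl)-4,6-dimethyl-5-(silyl enynyl)hepta-2,6-dienoate F5.
- A carbonyl-ene reaction with formaldehyde (paraformaldehyde, Me2AlCl, CH2Cl2) hydroxymethylates the allylic methyl group, and the route is rejoined at 15.

Step 6. The boron controller may give insufficient facial control or the wrong enolate geometry on this functionalised ester. The fallback sets out from 8 and replaces reagent control by substrate-independent relative control followed by resolution.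
- LiN(i-Pr)2 in THF/HMPA with TBSCl at −78 °C gives the silyl ketene acetal with the side chain cis to O–Si, F6.
- On warming it rearranges through the same chair to the racemic silyl ester F7.
- Aqueous acid hydrolyses this to the racemic (2R*,3S*)-acid F8.
- Crystallisation with 1-phenylethylamine (whichever enantiomer gives the less soluble salt of the wanted acid) gives the diastereomerically pure ammonium salt F9.
- Acidification returns the route at 9, which is methylated as in step 6.

Further compounds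
F1 | step 11 | methyl 2-{(1S,5S,6R)-6-(3-chloropropyl)-6-methyl-4-methylidene-5-[(2Z)-3-methyl-5-(trimethylsilyl)pent-2-en-4-yn-1-yl]-2-oxocyclohexyl}acetate | C[Si](C)(C)C#C/C(C)=C\C[C@H]1C(=C)CC(=O)[C@@H](CC(=O)OC)[C@]1(C)CCCCl
F2 | step 9 | (2R,3S,4E)-3-(3-chloropropyl)-6-methoxy-3-methyl-2-[(2Z)-3-methyl-5-(trimethylsilyl)pent-2-en-4-yn-1-yl]-6-oxohex-4-enoic acid | C[Si](C)(C)C#C/C(C)=C\C[C@H]([C@](/C=C/C(=O)OC)(CCCCl)C)C(=O)O
F3 | step 9 | methyl (2E,4S,5R)-6-chloro-4-(3-chloropropyl)-4-methyl-5-[(2Z)-3-methyl-5-(trimethylsilyl)pent-2-en-4-yn-1-yl]-6-oxohex-2-enoate | C[Si](C)(C)C#C/C(C)=C\C[C@H]([C@](/C=C/C(=O)OC)(CCCCl)C)C(Cl)=O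
F4 | step 9 | methyl (2E,4S,5R)-4-(3-chloropropyl)-4-methyl-5-[(2Z)-3-methyl-5-(trimethylsilyl)pent-2-en-4-yn-1-yl]-6-oxohept-2-enoate | C[Si](C)(C)C#C/C(C)=C\C[C@H]([C@](/C=C/C(=O)OC)(CCCCl)C)C(C)=O
F5 | step 9 | methyl (2E,4S,5S)-4-(3-chloropropyl)-4,6-dimethyl-5-[(2Z)-3-methyl-5-(trimethylsilyl)pent-2-en-4-yn-1-yl]hepta-2,6-dienoate | C[Si](C)(C)C#C/C(C)=C\C[C@H]([C@](/C=C/C(=O)OC)(CCCCl)C)C(C)=C
F6 | step 6 | tert-butyl({(1Z,4Z)-1-{[(2E)-6-chloro-3-methylhex-2-en-1-yl]oxy}-5-methyl-7-(trimethylsilyl)hepta-1,4-dien-6-yn-1-yl}oxy)dimethylsilane | C[Si](C)(C)C#C/C(C)=C\C/C=C(\O[Si](C)(C)C(C)(C)C)OC/C=C(\C)CCCCl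
F7 | step 6 | tert-butyldimethylsilyl rac-(2R*,3S*)-3-(3-chloropropyl)-3-methyl-2-[(2Z)-3-methyl-5-(trimethylsilyl)pent-2-en-4-yn-1-yl]pent-4-enoate | C[Si](C)(C)C#C/C(C)=C\CC(C(C=C)(CCCCl)C)C(=O)O[Si](C)(C)C(C)(C)C
F8 | step 6 | rac-(2R*,3S*)-3-(3-chloropropyl)-3-methyl-2-[(2Z)-3-methyl-5-(trimethylsilyl)pent-2-en-4-yn-1-yl]pent-4-enoic acid | C[Si](C)(C)C#C/C(C)=C\CC(C(C=C)(CCCCl)C)C(=O)O
F9 | step 6 | 1-phenylethylammonium (2R,3S)-3-(3-chloropropyl)-3-methyl-2-[(2Z)-3-methyl-5-(trimethylsilyl)pent-2-en-4-yn-1-yl]pent-4-enoate (configuration of the amine not encoded in the SMILES) | C[Si](C)(C)C#C/C(C)=C\C[C@H]([C@](C=C)(CCCCl)C)C(=O)[O-].CC([NH3+])c1ccccc1
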